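Remark on the chemistry (assumption): the target is read as the (3R,4R)-trans lactone, and C4 of 6, 7, 8 and 11 has the same spatial arrangement and the same descriptor R, so no structure needed correction; the ligand antipode that gives 4R in step 3 is to be settled in one scouting run, both antipodes being accessible.

## Structural features

The target 13 is a dibenzylbutyrolactone lignan. Ring C is the γ-butyrolactone (O1, carbonyl C2, C3, C4, C5); C3 carries a CH2 bound to ring A (4-hydroxy-3-methoxyphenyl) and C4 carries a CH2 bound to ring B (3,4,5-trimethoxyphenyl). C3 and C4 are neighbouring stereocentres, both R, so the two benzyl arms are trans on ring C. The fragile points are the free phenol of ring A (acidic, easily oxidised, incompatible with enolates and organometallics), the lactone (opened by hydroxide) and the acidic C3–H, whose epimerisation is tolerable only because trans is the more stable arrangement. The real difficulty is the absolute configuration at C4: this carbon bears H and three CH2 groups (C3H2, C5H2–O and CH2–ring B), so a reagent has to tell apart arms that differ only at the second atom. Once C4 is fixed, C3 follows from it by alkylation anti to the C4 arm. The key step uses the fact that C2 is a single carbon on C3: removing it leaves C3=C4(C5H2OH)(CH2–ring B), a 1,1-disubstituted allylic alcohol whose hydroxyl sits exactly where it can trap a new formyl carbon as the five-membered lactol. The ring A arm sits on the enolisable carbon and can therefore be added last as an electrophile.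

## Logic of the disconnections

13 ⇒ 12. The phenolic O–H is replaced by O–CH2Ph. The phenol would quench the enolate needed for the C3 bond, and a benzyl ether falls under neutral hydrogenolysis. The forward step must spare ring C; this is met because C5–O1 is not benzylic and no other benzylic C–O bond exists.

12 ⇒ 8 + 10 (through 11). The C3–CH2(ring A) bond is cut, because C3 is alpha to the C2 carbonyl and the arm can arrive as a benzylic halide. This removes ring A and one stereocentre and leaves a lactone with C4 as its only stereocentre. The forward step must alkylate once only and anti to the C4 arm.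

10 ⇒ 9. The C–Br bond is traced back to C–OH of a commercial benzylic alcohol. The forward step must not touch the benzyl ether, and the bromide should be used fresh.

8 ⇒ 7. C2 is taken down from the lactone to the lactol oxidation level, because the lactol is what the carbonylative step delivers. The oxidant must be mild towards electron-rich ring B.

7 ⇒ 5 (through 6). The O1–C2 hemiacetal bond and the C2–C3 bond are cut, which returns C2 to CO and H2. This removes ring C and the C4 stereocentre together and leaves an achiral alkene that already holds C3, C4, C5 and the whole ring B arm. The forward step must put the formyl group on the terminal carbon, deliver hydride to one face at C4, and avoid double-bond migration and hydrogenation. The hydroxyl of 5 is deliberately left free, since it both assists the catalyst and closes the lactol; a protecting group would add two steps and remove that assistance.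

5 ⇒ 4. The CH2OH group is traced back to an ester. The ester holds the double bond in the 1,1-disubstituted position during C–C bond formation and makes the allylic carbon of 2 strongly electrophilic. The forward step must reduce 1,2 and not 1,4.

4 ⇒ 1 + 2 (through 3). The ring B–CH2 bond is cut to an aryl nucleophile and an allylic bromide. With 2, direct and allylically transposed attack give the same product, and no statistical mono-substitution of a bis-electrophile is needed. The forward step must substitute at the allylic carbon faster than the aryl metal adds to the ester or to the product.

## Other disconnections considered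

Alternative 1: The cut is through both benzylic bonds of ring C at once, C4–C(ring B arm) and C3–CH2(ring A arm). In the forward direction the 2-lithio derivative of dithiane A2 adds 1,4 to the chiral butenolide A1 anti to the menthyloxy group, and the resulting lactone enolate is trapped in the same flask by bromide 10 of the chosen route anti to the new C4 substituent, giving A3.
- In favour: two C–C bonds and both ring C stereocentres arise in one operation under substrate control from a crystalline, diastereomerically pure acetal. The stereochemical outcome does not depend on a catalyst distinguishing two CH2 arms; on this point the alternative is the better plan.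
- Against: A1 and A2 must each be prepared, the auxiliary is stoichiometric, and the step needs a cryogenic organolithium. After the key step the dithiane has to be removed with a large excess of Raney Ni, which may also attack the benzyl ether. The C5 acetal carbon must then be reduced to CH2 and the ring re-closed, so a C5 stereocentre is built only to be erased.
- Comparison: A3 carries sulfur and auxiliary atoms that are discarded later, whereas 7 contains nothing superfluous. Mechanistically this is a stoichiometric conjugate addition and alkylation against a catalytic face-selective hydride insertion. The number of operations should be about equal, and the chosen plan should produce less waste.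

Alternative 2: The cut is through two C–C bonds of ring A, which is built last. In the forward direction pyrrolidine and acetic acid join aldehyde A4 and enone A5 by enamine Michael addition and intramolecular aldol condensation to cyclohexenone A6, which is then dehydrogenated to 13.
- In favour: the phenol appears free with no protecting group (better on protecting-group economy), the methoxy/hydroxy pattern is fixed by construction, and the ring-forming step needs no precious metal and no pressurised gas (better on operational safety). The new ring stereocentre is irrelevant.
- Against: ring A can be bought, so building it spends steps on a solved problem. A4 already contains both stereocentres, so this disconnection leaves the central difficulty untouched and still depends on an asymmetric route to lactone 8. Making A4 from 8 needs a three-carbon arm and an oxidation. The amine and acid may epimerise C3 or open the lactone, A5 is prone to polymerise, and the final aromatisation needs an oxidant that spares ring B and two benzylic CH2 groups.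
- Comparison: this changes only the endgame, its key step sets no stereocentre, and it should be several steps longer than the chosen plan.

Alternative 3: The cut removes O1 from between C2 and C5, leading to the prochiral cyclobutanone A7. In the forward direction a Baeyer–Villiger monooxygenase with NADPH recycling and O2 inserts oxygen into one of the two enantiotopic C(=O)–CH2 bonds to give A8, which is identical with lactone 8.
- In favour: the lactone arrives at the right oxidation level, so the oxidation of step 4 is saved (better by one step at that stage). The medium is water and air at ambient pressure, with no CO and no precious metal (better on operational safety). There is no regiochemical question, since both migrating groups are the same CH2.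
- Against: A7 is not an article of commerce and would take about three operations by a ketene [2+2] route, which spends the saving before the key step. The sense of induction is fixed by the enzyme pocket and cannot be inverted by taking a mirror-image catalyst, whereas both ligand antipodes are available for step 3; on this point the chosen plan is better. The bulky, poorly soluble substrate may be accepted only at high dilution.
- Comparison: both key steps desymmetrise an achiral precursor that holds ring B and C3 to C5. A7 already contains C2, whereas 5 receives it from CO. Mechanistically one is migration of an enantiotopic CH2 in a Criegee intermediate and the other is face-selective Rh–H insertion. Step economy up to 8 should be equal.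

Key step: step 3

## Route

Step 1
Reactants: 1 5-bromo-1,2,3-trimethoxybenzene; 2 ethyl 2-(bromomethyl)acrylate
Product: 4 ethyl 2-(3,4,5-trimethoxybenzyl)acrylate, via (3,4,5-trimethoxyphenyl)magnesium bromide 3 (not isolated)
Conditions: Mg, I2 (cat.), THF, reflux; then added to 2, CuI (10 mol%), THF, −40 → 0 °C
Reagents that add atoms: none
Why: Grignard formation followed by copper-catalysed allylic substitution; SN2 and SN2' attack on 2 give the same product, and inverse addition at low temperature keeps the aryl metal away from the ester and from the acrylate product.

Step 2
Reactants: 4 ethyl 2-(3,4,5-trimethoxybenzyl)acrylate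
Product: 5 2-(3,4,5-trimethoxybenzyl)prop-2-en-1-ol
Conditions: i-Bu2AlH (2.3 equiv), CH2Cl2, −78 → 0 °C; aq. KNaC4H4O6 (potassium sodium tartrate) work-up
Reagents that add atoms: none
Why: 1,2-Reduction of an alpha-substituted acrylate by an electrophilic aluminium hydride, which should give the allylic alcohol with the double bond in place; 5 is purified carefully so that no copper, halide or alkene isomer reaches the rhodium catalyst.

Step 3
Reactants: 5 2-(3,4,5-trimethoxybenzyl)prop-2-en-1-ol
Product: 7 (4R)-4-(3,4,5-trimethoxybenzyl)tetrahydrofuran-2-ol (both anomers), via (3R)-4-hydroxy-3-(3,4,5-trimethoxybenzyl)butanal 6 (not isolated)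
Conditions: Rh(acac)(CO)2 (1 mol%), YanPhos-type binaphthyl phosphine–phosphoramidite ligand (3 mol%, antipode chosen for 4R), CO/H2 1:1 (10 bar), toluene, 60 °C, pressure vessel
Reagents that add atoms: carbon monoxide, [C-]#[O+]
Why: Rh(acac)(CO)2, the ligand and syngas form a chiral hydrido carbonyl complex of monovalent rhodium that binds the alkene of 5; the hydride migrates to the internal carbon (the future C4) and rhodium takes the terminal CH2, because the alternative tertiary alkyl–rhodium is crowded and could only lead to a quaternary aldehyde. CO insertion gives the acyl complex, and hydrogenolysis (oxidative addition of H2 to a trivalent rhodium dihydride, then reductive elimination) releases hydroxy aldehyde 6 with the new C2–C3 bond. 6 should close at once to lactol 7 by 5-exo-trig attack of the C5 hydroxyl on the formyl carbon (O1–C2 bond), which also shields the aldehyde from further reduction. The closest known reaction type is the rhodium-catalysed asymmetric hydroformylation of 1,1-disubstituted allylic alcohols with phosphine–phosphoramidite ligands, which gives beta-substituted lactols. The C4 stereocentre is set under catalyst control: the chiral pocket, assisted by the free hydroxyl, tells the CH2OH arm from the CH2–ring B arm and so fixes the alkene face that receives the hydride. The anomeric carbon C2 forms as a mixture, which does not matter because step 4 turns it into the carbonyl. The step needs regioselectivity for the terminal carbon (secured by the 1,1-disubstitution), enantioface selectivity (ligand plus hydroxyl) and chemoselectivity over double-bond migration and hydrogenation (moderate temperature, excess ligand, sufficient CO pressure).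

Step 4
Reactants: 7 (4R)-4-(3,4,5-trimethoxybenzyl)tetrahydrofuran-2-ol
Product: 8 (4R)-4-(3,4,5-trimethoxybenzyl)dihydrofuran-2(3H)-one
Conditions: Ag2CO3 on Celite (excess), toluene, reflux
Reagents that add atoms: none
Why: Fétizon oxidation of a lactol to the lactone under neutral conditions; ring B is not attacked and C4, which is beta to the carbonyl, cannot epimerise.

Step 5
Reactants: 9 4-benzyloxy-3-methoxybenzyl alcohol
Product: 10 4-benzyloxy-3-methoxybenzyl bromide
Conditions: PBr3 (0.4 equiv), Et2O, 0 °C; used at once
Reagents that add atoms: phosphorus tribromide, BrP(Br)Br
Why: Conversion of an electron-rich benzylic alcohol to the bromide through its phosphite ester; the aryl benzyl ether should survive the short exposure at 0 °C.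

Step 6
Reactants: 8 (4R)-4-(3,4,5-trimethoxybenzyl)dihydrofuran-2(3H)-one; 10 4-benzyloxy-3-methoxybenzyl bromide
Product: 12 (3R,4R)-3-(4-benzyloxy-3-methoxybenzyl)-4-(3,4,5-trimethoxybenzyl)dihydrofuran-2(3H)-one, via lithium (4R)-4-(3,4,5-trimethoxybenzyl)-4,5-dihydrofuran-2-olate 11 (not isolated)
Conditions: LiN(SiMe3)2 (1.1 equiv), THF, −78 °C; then 10, DMPU, −78 → −30 °C
Reagents that add atoms: none
Why: Alkylation of a lactone enolate; the C4 arm blocks one face of the planar enolate, so the bromide should enter anti and give the 3,4-trans (3R) product, which is also the more stable epimer.

Step 7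
Reactants: 12 (3R,4R)-3-(4-benzyloxy-3-methoxybenzyl)-4-(3,4,5-trimethoxybenzyl)dihydrofuran-2(3H)-one
Product: 13 (3R,4R)-3-(4-hydroxy-3-methoxybenzyl)-4-(3,4,5-trimethoxybenzyl)dihydrofuran-2(3H)-one
Conditions: H2 (1 atm), Pd/C (10%), EtOAc, rt
Reagents that add atoms: none
Why: Hydrogenolysis of the aryl benzyl ether under neutral conditions; the lactone, the methyl ethers and both stereocentres should be untouched, since no other benzylic C–O bond is present.

## Compound list

1 | 5-bromo-1,2,3-trimethoxybenzene | COc1cc(Br)cc(OC)c1OC | starting material
2 | ethyl 2-(bromomethyl)acrylate | C=C(CBr)C(=O)OCC | starting material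
3 | (3,4,5-trimethoxyphenyl)magnesium bromide | COc1cc([Mg]Br)cc(OC)c1OC | intermediate
4 | ethyl 2-(3,4,5-trimethoxybenzyl)acrylate | C=C(Cc1cc(OC)c(OC)c(OC)c1)C(=O)OCC | intermediate
5 | 2-(3,4,5-trimethoxybenzyl)prop-2-en-1-ol | COc1cc(CC(=C)CO)cc(OC)c1OC | intermediate
6 | (3R)-4-hydroxy-3-(3,4,5-trimethoxybenzyl)butanal | O=CC[C@@H](Cc1cc(OC)c(OC)c(OC)c1)CO | intermediate
7 | (4R)-4-(3,4,5-trimethoxybenzyl)tetrahydrofuran-2-ol (both anomers) | OC1C[C@@H](Cc2cc(OC)c(OC)c(OC)c2)CO1 | intermediate
8 | (4R)-4-(3,4,5-trimethoxybenzyl)dihydrofuran-2(3H)-one | O=C1C[C@@H](Cc2cc(OC)c(OC)c(OC)c2)CO1 | intermediate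
9 | 4-benzyloxy-3-methoxybenzyl alcohol | COc1cc(CO)ccc1OCc1ccccc1 | starting material
10 | 4-benzyloxy-3-methoxybenzyl bromide | COc1cc(CBr)ccc1OCc1ccccc1 | intermediate
11 | lithium (4R)-4-(3,4,5-trimethoxybenzyl)-4,5-dihydrofuran-2-olate | [Li]OC1=C[C@@H](Cc2cc(OC)c(OC)c(OC)c2)CO1 | intermediate
12 | (3R,4R)-3-(4-benzyloxy-3-methoxybenzyl)-4-(3,4,5-trimethoxybenzyl)dihydrofuran-2(3H)-one | COc1cc(C[C@H]2C(=O)OC[C@@H]2Cc2cc(OC)c(OC)c(OC)c2)ccc1OCc1ccccc1 | intermediate
13 | (3R,4R)-3-(4-hydroxy-3-methoxybenzyl)-4-(3,4,5-trimethoxybenzyl)dihydrofuran-2(3H)-one | COc1cc(C[C@H]2C(=O)OC[C@@H]2Cc2cc(OC)c(OC)c(OC)c2)ccc1O | target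

Total step count: 7. Longest linear sequence: 6 steps (steps 1, 2, 3, 4, 6, 7).

## Steps least certain to work

Step 3 (key step). The most likely failure is poor enantioface discrimination, because the two arms on the prochiral carbon are both CH2 groups. Double-bond migration into conjugation with ring B or towards the enol, and simple hydrogenation, may also compete. The fallback abandons catalytic carbonylation and sets out from 1. Grignard reagent 3 is quenched with DMF to give 3,4,5-trimethoxybenzaldehyde F1. Stobbe condensation with dimethyl succinate (NaOMe, MeOH) should give (E)-3-(methoxycarbonyl)-4-(3,4,5-trimethoxyphenyl)but-3-enoic acid F2. Asymmetric hydrogenation with [Rh(cod)2]BF4 and a DuPhos-type bisphospholane, the antipode chosen for R, should give (3R)-3-(methoxycarbonyl)-4-(3,4,5-trimethoxyphenyl)butanoic acid F3. Reduction of the ester in the presence of the carboxylate salt (CaCl2/NaBH4, EtOH) and acidification should then close the ring. The fallback comes back to the route at 8 and bypasses 4 to 7.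

Step 6. Proton exchange between product 12 and enolate 11 may cause double alkylation at C3 and leave 8 unchanged, and the labile bromide 10 may decompose before it is consumed. The fallback replaces alkylation by an aldol and reductive sequence and sets out from 8 and 9. Alcohol 9 is oxidised with MnO2 (CH2Cl2) to 4-benzyloxy-3-methoxybenzaldehyde F4. Enolate 11 is added to F4 at −78 °C to give (3S,4R)-3-[(4-benzyloxy-3-methoxyphenyl)(hydroxy)methyl]-4-(3,4,5-trimethoxybenzyl)dihydrofuran-2(3H)-one F5 as carbinol epimers, trans on ring C; the alkoxide product cannot react a second time. Hydrogenolysis (H2, Pd/C, AcOH, trace HClO4) should remove the benzylic hydroxyl and the benzyl ether together. The fallback comes back to the route at 13.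

Step 1. The aryl Grignard may add to the ester or in conjugate fashion to product 4, or homocouple. The fallback changes the mechanism to palladium-catalysed cross-coupling and sets out from 1. Bromine–lithium exchange (n-BuLi, THF, −78 °C), B(OMe)3 and acidic work-up give (3,4,5-trimethoxyphenyl)boronic acid F6. F6 is coupled with 2 under Pd(PPh3)4 (zerovalent palladium) and K2CO3 in aqueous THF through a π-allyl intermediate. The fallback comes back to the route at 4.

Step 2. Partial conjugate reduction may give the saturated alcohol, which would be hard to separate from 5 and is inert in step 3. The fallback avoids any hydride reduction and sets out from 1. Grignard reagent 3 is coupled under CuI catalysis with an excess of purchased 2-methylenepropane-1,3-diyl diacetate to give 2-(3,4,5-trimethoxybenzyl)allyl acetate F7. Methanolysis (K2CO3, MeOH) then frees the alcohol. The fallback comes back to the route at 5 and bypasses 4.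

Further compounds
F1 | step 3 | 3,4,5-trimethoxybenzaldehyde | COc1cc(C=O)cc(OC)c1OC
F2 | step 3 | (E)-3-(methoxycarbonyl)-4-(3,4,5-trimethoxyphenyl)but-3-enoic acid | COC(=O)/C(CC(=O)O)=C/c1cc(OC)c(OC)c(OC)c1
F3 | step 3 | (3R)-3-(methoxycarbonyl)-4-(3,4,5-trimethoxyphenyl)butanoic acid | COC(=O)[C@@H](CC(=O)O)Cc1cc(OC)c(OC)c(OC)c1
F4 | step 6 | 4-benzyloxy-3-methoxybenzaldehyde | COc1cc(C=O)ccc1OCc1ccccc1
F5 | step 6 | (3S,4R)-3-[(4-benzyloxy-3-methoxyphenyl)(hydroxy)methyl]-4-(3,4,5-trimethoxybenzyl)dihydrofuran-2(3H)-one (carbinol epimers) | COc1cc(C(O)[C@H]2C(=O)OC[C@@H]2Cc2cc(OC)c(OC)c(OC)c2)ccc1OCc1ccccc1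
F6 | step 1 | (3,4,5-trimethoxyphenyl)boronic acid | COc1cc(B(O)O)cc(OC)c1OC
F7 | step 2 | 2-(3,4,5-trimethoxybenzyl)allyl acetate | COc1cc(CC(=C)COC(C)=O)cc(OC)c1OC
A1 | alternative 1 | (5R)-5-[(1R,2S,5R)-2-isopropyl-5-methylcyclohexyloxy]furan-2(5H)-one | O=C1C=C[C@H](O[C@@H]2C[C@H](C)CC[C@H]2C(C)C)O1
A2 | alternative 1 | 2-(3,4,5-trimethoxyphenyl)-1,3-dithiane | COc1cc(C2SCCCS2)cc(OC)c1OC
A3 | alternative 1 | (3R,4R,5R)-3-(4-benzyloxy-3-methoxybenzyl)-5-[(1R,2S,5R)-2-isopropyl-5-methylcyclohexyloxy]-4-[2-(3,4,5-trimethoxyphenyl)-1,3-dithian-2-yl]dihydrofuran-2(3H)-one | COc1cc(C[C@H]2C(=O)O[C@@H](O[C@@H]3C[C@H](C)CC[C@H]3C(C)C)[C@@H]2C4(SCCCS4)c5cc(OC)c(OC)c(OC)c5)ccc1OCc6ccccc6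
A4 | alternative 2 | 3-[(3R,4R)-2-oxo-4-(3,4,5-trimethoxybenzyl)tetrahydrofuran-3-yl]propanal | O=CCC[C@H]1C(=O)OC[C@@H]1Cc1cc(OC)c(OC)c(OC)c1
A5 | alternative 2 | 1-methoxybut-3-en-2-one | COCC(=O)C=C
A6 | alternative 2 | 2-methoxy-4-{[(3R,4R)-2-oxo-4-(3,4,5-trimethoxybenzyl)tetrahydrofuran-3-yl]methyl}cyclohex-2-en-1-one (mixture at the ring carbon) | COC1=CC(C[C@H]2C(=O)OC[C@@H]2Cc2cc(OC)c(OC)c(OC)c2)CCC1=O
A7 | alternative 3 | 3-(3,4,5-trimethoxybenzyl)cyclobutan-1-one | COc1cc(CC2CC(=O)C2)cc(OC)c1OC
A8 | alternative 3 | (4R)-4-(3,4,5-trimethoxybenzyl)dihydrofuran-2(3H)-one (identical with 8) | O=C1C[C@@H](Cc2cc(OC)c(OC)c(OC)c2)CO1
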